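Everything rests on cutting the C3–C3a bond of the cis-dihydrobenzofuran ring (O1, C2, C3, C3a, C7a). The feature used is that C3 carries a CH2OH arm and hangs on C3a, the arene carbon beside O1-bearing C7a. A carbanion at C3a attacking the substituted end of an oxirane tethered through O1 and C2 produces just this array. In one operation the key step hides the aldehyde, trades bromine for lithium, closes the five-membered ring, fixes C3 by inversion and uncovers the primary alcohol. Its precursor is the threo (R,R) 1-aryl-2,3-epoxypropyl ether of 5-bromovanillin. The furofuran follows from a lactone aldol and two SN2 etherifications, avoiding acid able to ionise C2–O1.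

Key step: step 5

Assumption: the 2,3-cis (2S,3S) dihydrobenzofuran encoded in the SMILES is taken as drawn, and the furofuran is 7S,8R,7'S,8'R in lignan numbering (C7–C8–C9 on the benzofuran side, C7'–C8'–C9' on the syringyl side).
Abbreviations in names: BF = (2S,3S)-3-[(tert-butyldiphenylsilyloxy)methyl]-7-methoxy-2-[3-methoxy-4-(triisopropylsilyloxy)phenyl]-2,3-dihydrobenzofuran-5-yl; Syr = 3,5-dimethoxy-4-(triisopropylsilyloxy)phenyl.

Step 1
Reactants: 1 vanillin
Product: 2 3-methoxy-4-(triisopropylsilyloxy)benzaldehyde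
Conditions: i-Pr3SiCl, imidazole, DMF, rt
Reagents that add atoms: chlorotriisopropylsilane, CC(C)[Si](Cl)(C(C)C)C(C)C
Why: Phenol silylation (silyl ether formation) is routine, and the bulky triisopropylsilyl group is chosen over a smaller silyl group because it must resist the lithium, potassium and aluminium alkoxides of steps 5, 14 and 15.

Step 2
Reactants: 2 3-methoxy-4-(triisopropylsilyloxy)benzaldehyde; 3 vinylmagnesium bromide
Product: 4 rac-1-[3-methoxy-4-(triisopropylsilyloxy)phenyl]prop-2-en-1-ol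
Conditions: THF, −78 → 0 °C; aq. NH4Cl
Reagents that add atoms: none
Why: Grignard 1,2-addition to an aromatic aldehyde gives the allylic alcohol as a racemate, whose carbinol centre is sorted out in step 3.

Step 3
Reactants: 4 rac-1-[3-methoxy-4-(triisopropylsilyloxy)phenyl]prop-2-en-1-ol
Product: 5 (S)-[3-methoxy-4-(triisopropylsilyloxy)phenyl][(R)-oxiran-2-yl]methanol (erythro)
Conditions: Ti(OiPr)4 (0.15 equiv), L-(+)-diisopropyl tartrate (0.18 equiv), t-BuOOH (0.45 equiv), 4 Å molecular sieves, CH2Cl2, −20 °C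
Reagents that add atoms: tert-butyl hydroperoxide, CC(C)(C)OO
Why: In the Sharpless kinetic-resolution epoxidation with L-(+)-tartrate the R allylic alcohol should be epoxidised much faster than its mirror image and on the face that gives the erythro product, so the catalyst fixes both the carbinol carbon (S after the priority change) and the oxirane carbon (R), and conversion is held below one half to protect the enantiopurity of the epoxide.

Step 4
Reactants: 5 (S)-[3-methoxy-4-(triisopropylsilyloxy)phenyl][(R)-oxiran-2-yl]methanol; 6 5-bromovanillin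
Product: 7 3-bromo-5-methoxy-4-{(R)-[3-methoxy-4-(triisopropylsilyloxy)phenyl][(R)-oxiran-2-yl]methoxy}benzaldehyde (threo)
Conditions: PPh3, DIAD, toluene–THF (4:1), −20 → 0 °C
Reagents that add atoms: none
Why: In the Mitsunobu etherification the acidic phenol displaces the oxyphosphonium group by SN2 inversion, turning the S carbinol into the R aryl ether, while the non-polar medium, the low temperature and the electron-withdrawing oxirane next to the reacting carbon work against ionisation.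

Step 5
Reactants: 7 3-bromo-5-methoxy-4-{(R)-[3-methoxy-4-(triisopropylsilyloxy)phenyl][(R)-oxiran-2-yl]methoxy}benzaldehyde
Product: 11 (2S,3S)-3-(hydroxymethyl)-7-methoxy-2-[3-methoxy-4-(triisopropylsilyloxy)phenyl]-2,3-dihydrobenzofuran-5-carbaldehyde, via lithium α-morpholino alkoxide 8 (not isolated), via aryllithium 9 (not isolated), via cyclised dilithium dialkoxide 10 (not isolated)
Conditions: morpholine + n-BuLi (1.05 equiv each), THF, −78 °C, then 7, 20 min; n-BuLi (1.1 equiv), −95 °C, warm to −40 °C; aq. NH4Cl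
Reagents that add atoms: none
Why: Lithium morpholide adds to the aldehyde of 7 at −78 °C and parks it as the α-amino alkoxide 8, after which n-BuLi exchanges the bromine, which lies ortho to the ether oxygen, to give aryllithium 9 faster than it can touch the oxirane. The carbanion at C3a then attacks the nearer oxirane carbon anti to its C–O bond, which forges C3–C3a and expels the primary alkoxide (10), and aqueous ammonium chloride returns the aldehyde and the alcohol. The closest known reaction type is the Parham cyclisation of ortho-lithiated aryl glycidyl ethers to 3-(hydroxymethyl)-2,3-dihydrobenzofurans. The ring O1–C2–C3–C3a–C7a closes in the 5-exo-tet mode. C3 is the only new stereocentre and is controlled by SN2 inversion of the R oxirane carbon while C2 is a bystander, so the threo ether can lead only to the 2,3-cis (2S,3S) product. The step needs inner-carbon (5-exo) rather than terminal (6-endo) opening, secured by the short O1–C2 tether and by adding no Lewis acid, and it needs exchange and ring closure to outrun proton transfer from the benzylic C2–H, secured by the fast Br/Li exchange at −95 °C and the proximity of the oxirane.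

Step 6
Reactants: 11 (2S,3S)-3-(hydroxymethyl)-7-methoxy-2-[3-methoxy-4-(triisopropylsilyloxy)phenyl]-2,3-dihydrobenzofuran-5-carbaldehyde
Product: 12 (2S,3S)-3-[(tert-butyldiphenylsilyloxy)methyl]-7-methoxy-2-[3-methoxy-4-(triisopropylsilyloxy)phenyl]-2,3-dihydrobenzofuran-5-carbaldehyde (BF–CHO)
Conditions: t-BuPh2SiCl, imidazole, DMF, rt
Reagents that add atoms: tert-butylchlorodiphenylsilane, CC(C)(C)[Si](Cl)(c1ccccc1)c1ccccc1
Why: Silyl ether formation on the primary alcohol removes the only acidic proton before the enolate chemistry, and the tert-butyldiphenylsilyl group outlasts the mild acid of step 15 yet leaves with fluoride in step 17.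

Step 7
Reactants: 13 syringaldehyde
Product: 14 3,5-dimethoxy-4-(triisopropylsilyloxy)benzaldehyde (Syr–CHO)
Conditions: i-Pr3SiCl, imidazole, DMF, 40 °C
Reagents that add atoms: chlorotriisopropylsilane, CC(C)[Si](Cl)(C(C)C)C(C)C
Why: Phenol silylation (silyl ether formation) works on this flanked phenol with gentle warming and gives a group that survives every basic and hydridic step that follows.

Step 8
Reactants: 15 (S)-4-benzyl-1,3-oxazolidin-2-one; 16 pent-4-enoyl chloride
Product: 17 (S)-4-benzyl-3-(pent-4-enoyl)-1,3-oxazolidin-2-one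
Conditions: Et3N, DMAP (cat.), CH2Cl2, 0 °C → rt
Reagents that add atoms: none
Why: N-acylation of the oxazolidinone by an acid chloride under DMAP catalysis (nucleophilic acyl substitution) is a standard way to load the auxiliary.

Step 9
Reactants: 17 (S)-4-benzyl-3-(pent-4-enoyl)-1,3-oxazolidin-2-one; 14 3,5-dimethoxy-4-(triisopropylsilyloxy)benzaldehyde
Product: 19 (S)-4-benzyl-3-{(2S)-2-[(S)-Syr(hydroxy)methyl]pent-4-enoyl}-1,3-oxazolidin-2-one, via dibutylboron Z-enolate 18 (not isolated)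
Conditions: n-Bu2BOTf, Et3N, CH2Cl2, −78 → 0 °C; 14, −78 → 0 °C; H2O2, MeOH, pH 7 buffer
Reagents that add atoms: none
Why: In the Evans syn aldol the Z boron enolate reacts through a Zimmerman–Traxler chair on the face left open by the benzyl group of the S auxiliary, which sets the future C8' and C7' with the syn relation and the absolute sense found in the target.

Step 10
Reactants: 19 (S)-4-benzyl-3-{(2S)-2-[(S)-Syr(hydroxy)methyl]pent-4-enoyl}-1,3-oxazolidin-2-one
Product: 20 (S)-4-benzyl-3-{(2S)-2-[(S)-Syr(triethylsilyloxy)methyl]pent-4-enoyl}-1,3-oxazolidin-2-one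
Conditions: Et3SiOTf, 2,6-lutidine, CH2Cl2, −78 → 0 °C
Reagents that add atoms: triethylsilyl trifluoromethanesulfonate, CC[Si](CC)(CC)OS(=O)(=O)C(F)(F)F
Why: Silyl ether formation with the triflate and a hindered base caps the crowded aldol hydroxyl without retro-aldol, and triethylsilyl is chosen because it alone is lost under the mild acid of step 15.

Step 11
Reactants: 20 (S)-4-benzyl-3-{(2S)-2-[(S)-Syr(triethylsilyloxy)methyl]pent-4-enoyl}-1,3-oxazolidin-2-one
Product: 21 (2R)-2-[(S)-Syr(triethylsilyloxy)methyl]pent-4-en-1-ol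
Conditions: LiBH4, MeOH (1 equiv), Et2O, 0 °C
Reagents that add atoms: none
Why: Reductive removal of the oxazolidinone auxiliary with LiBH4 turns the imide carbonyl into the C9' CH2OH without touching the alkene, the silyl ethers or either stereocentre.

Step 12
Reactants: 21 (2R)-2-[(S)-Syr(triethylsilyloxy)methyl]pent-4-en-1-ol
Product: 23 (4R)-4-[(S)-Syr(triethylsilyloxy)methyl]tetrahydrofuran-2-ol (anomer mixture), via γ-hydroxy aldehyde 22 (not isolated)
Conditions: OsO4 (2 mol %), NaIO4 (4 equiv), 2,6-lutidine, dioxane–H2O (3:1), rt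
Reagents that add atoms: sodium periodate NaIO4 (oxygen source, relayed by OsO4), [Na+].[O-]I(=O)(=O)=O
Why: Lemieux–Johnson cleavage removes the terminal CH2 and the freed aldehyde is captured at once by the C9' hydroxyl as a five-membered lactol, with no chain stereocentre involved.

Step 13
Reactants: 23 (4R)-4-[(S)-Syr(triethylsilyloxy)methyl]tetrahydrofuran-2-ol
Product: 24 (4R)-4-[(S)-Syr(triethylsilyloxy)methyl]dihydrofuran-2(3H)-one
Conditions: Pr4N[RuO4] (5 mol %), N-methylmorpholine N-oxide, 4 Å molecular sieves, CH2Cl2, rt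
Reagents that add atoms: none
Why: Ley–Griffith oxidation of a lactol to the γ-lactone runs under neutral conditions that spare both silyl ethers.

Step 14
Reactants: 24 (4R)-4-[(S)-Syr(triethylsilyloxy)methyl]dihydrofuran-2(3H)-one; 12 BF–CHO
Product: 26 (3S,4R)-3-[(S)-BF(hydroxy)methyl]-4-[(S)-Syr(triethylsilyloxy)methyl]dihydrofuran-2(3H)-one, via potassium lactone enolate 25 (not isolated)
Conditions: 24 (1.3 equiv), KN(SiMe3)2 (1.25 equiv), toluene–THF, −78 °C; 12; AcOH quench at −78 °C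
Reagents that add atoms: none
Why: In this aldol addition of a lactone enolate the aldehyde approaches the ring face opposite the C8' substituent, which sets C8 trans, and the weakly coordinating potassium enolate is expected to react through an open transition state that favours the syn (erythro) carbinol needed at C7.

Step 15
Reactants: 26 (3S,4R)-3-[(S)-BF(hydroxy)methyl]-4-[(S)-Syr(triethylsilyloxy)methyl]dihydrofuran-2(3H)-one
Product: 28 (1S,2R,3R,4S)-1-BF-4-Syr-2,3-bis(hydroxymethyl)butane-1,4-diol, via triethylsilyl-protected triol 27 (not isolated)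
Conditions: LiAlH4, THF, 0 °C; H2O–NaOH work-up; crude 27, PPTS (0.1 equiv), MeOH–CH2Cl2, 0 °C → rt
Reagents that add atoms: none
Why: Hydride reduction of the lactone to the diol followed by acid-catalysed methanolysis of the triethylsilyl ether gives the tetraol, any silyl migration during the reduction being harmless since that group is removed wherever it sits, and PPTS is too weak to ionise C2–O1 or to cleave the other silyl ethers.

Step 16
Reactants: 28 (1S,2R,3R,4S)-1-BF-4-Syr-2,3-bis(hydroxymethyl)butane-1,4-diol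
Product: 30 (1S,3aR,4S,6aR)-1-BF-4-Syr-tetrahydro-1H,3H-furo[3,4-c]furan, via bis(methanesulfonate) 29 (not isolated)
Conditions: MsCl (2.2 equiv), pyridine, 0 °C → rt
Reagents that add atoms: none
Why: In this double Williamson-type cycloetherification both primary alcohols are sulfonylated at 0 °C before either ring closes, then each benzylic hydroxyl displaces the mesylate four atoms away in a 5-exo-tet SN2 step at a CH2 carbon, so C7 and C7' keep their configuration, both aryl groups end up exo and the medium stays basic throughout.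

Step 17
Reactants: 30 (1S,3aR,4S,6aR)-1-BF-4-Syr-tetrahydro-1H,3H-furo[3,4-c]furan
Product: 31 4-[(1S,3aR,4S,6aR)-4-{(2S,3S)-2-(4-hydroxy-3-methoxyphenyl)-3-(hydroxymethyl)-7-methoxy-2,3-dihydrobenzofuran-5-yl}tetrahydro-1H,3H-furo[3,4-c]furan-1-yl]-2,6-dimethoxyphenol (target)
Conditions: Bu4NF (4 equiv), AcOH (4 equiv), THF, 0 °C → rt
Reagents that add atoms: none
Why: Fluoride desilylation buffered with acetic acid removes all three silyl groups while keeping the guaiacyl phenol protonated, which blocks quinone-methide opening of C2–O1 and so preserves the cis ring.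

Compound list
1 | vanillin | COc1cc(C=O)ccc1O | starting material
2 | 3-methoxy-4-(triisopropylsilyloxy)benzaldehyde | COc1cc(C=O)ccc1O[Si](C(C)C)(C(C)C)C(C)C | intermediate
3 | vinylmagnesium bromide | C=C[Mg]Br | starting material
4 | rac-1-[3-methoxy-4-(triisopropylsilyloxy)phenyl]prop-2-en-1-ol | COc1cc(C(O)C=C)ccc1O[Si](C(C)C)(C(C)C)C(C)C | intermediate
5 | (S)-[3-methoxy-4-(triisopropylsilyloxy)phenyl][(R)-oxiran-2-yl]methanol | COc1cc([C@H](O)[C@H]2CO2)ccc1O[Si](C(C)C)(C(C)C)C(C)C | intermediate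
6 | 5-bromovanillin | COc1cc(C=O)cc(Br)c1O | starting material
7 | 3-bromo-5-methoxy-4-{(R)-[3-methoxy-4-(triisopropylsilyloxy)phenyl][(R)-oxiran-2-yl]methoxy}benzaldehyde | COc1cc([C@@H](Oc2c(OC)cc(C=O)cc2Br)[C@H]2CO2)ccc1O[Si](C(C)C)(C(C)C)C(C)C | intermediate
8 | lithium α-morpholino alkoxide of 7 | COc1cc([C@@H](Oc2c(OC)cc(C([O-])N3CCOCC3)cc2Br)[C@H]2CO2)ccc1O[Si](C(C)C)(C(C)C)C(C)C.[Li+] | intermediate
9 | aryllithium from 8 (Li in place of Br) | COc1cc([C@@H](Oc2c(OC)cc(C([O-])N3CCOCC3)cc2[Li])[C@H]2CO2)ccc1O[Si](C(C)C)(C(C)C)C(C)C.[Li+] | intermediate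
10 | cyclised dilithium dialkoxide (masked aldehyde, C3 CH2OLi) | COc1cc([C@H]2Oc3c(OC)cc(C([O-])N4CCOCC4)cc3[C@H]2C[O-])ccc1O[Si](C(C)C)(C(C)C)C(C)C.[Li+].[Li+] | intermediate
11 | (2S,3S)-3-(hydroxymethyl)-7-methoxy-2-[3-methoxy-4-(triisopropylsilyloxy)phenyl]-2,3-dihydrobenzofuran-5-carbaldehyde | COc1cc([C@H]2Oc3c(OC)cc(C=O)cc3[C@H]2CO)ccc1O[Si](C(C)C)(C(C)C)C(C)C | intermediate
12 | (2S,3S)-3-[(tert-butyldiphenylsilyloxy)methyl]-7-methoxy-2-[3-methoxy-4-(triisopropylsilyloxy)phenyl]-2,3-dihydrobenzofuran-5-carbaldehyde | COc1cc([C@H]2Oc3c(OC)cc(C=O)cc3[C@H]2CO[Si](c4ccccc4)(c5ccccc5)C(C)(C)C)ccc1O[Si](C(C)C)(C(C)C)C(C)C | intermediate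
13 | syringaldehyde | COc1cc(C=O)cc(OC)c1O | starting material
14 | 3,5-dimethoxy-4-(triisopropylsilyloxy)benzaldehyde | COc1cc(C=O)cc(OC)c1O[Si](C(C)C)(C(C)C)C(C)C | intermediate
15 | (S)-4-benzyl-1,3-oxazolidin-2-one | O=C1N[C@@H](Cc2ccccc2)CO1 | starting material
16 | pent-4-enoyl chloride | C=CCCC(=O)Cl | starting material
17 | (S)-4-benzyl-3-(pent-4-enoyl)-1,3-oxazolidin-2-one | C=CCCC(=O)N1[C@@H](Cc2ccccc2)COC1=O | intermediate
18 | dibutylboron Z-enolate of 17 | C=CC/C=C(\OB(CCCC)CCCC)N1[C@@H](Cc2ccccc2)COC1=O | intermediate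
19 | (S)-4-benzyl-3-{(2S)-2-[(S)-Syr(hydroxy)methyl]pent-4-enoyl}-1,3-oxazolidin-2-one | C=CC[C@H](C(=O)N1[C@@H](Cc2ccccc2)COC1=O)[C@H](O)c1cc(OC)c(O[Si](C(C)C)(C(C)C)C(C)C)c(OC)c1 | intermediate
20 | triethylsilyl ether of 19 | C=CC[C@H](C(=O)N1[C@@H](Cc2ccccc2)COC1=O)[C@H](O[Si](CC)(CC)CC)c1cc(OC)c(O[Si](C(C)C)(C(C)C)C(C)C)c(OC)c1 | intermediate
21 | (2R)-2-[(S)-Syr(triethylsilyloxy)methyl]pent-4-en-1-ol | C=CC[C@H](CO)[C@H](O[Si](CC)(CC)CC)c1cc(OC)c(O[Si](C(C)C)(C(C)C)C(C)C)c(OC)c1 | intermediate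
22 | (3R)-3-(hydroxymethyl)-4-Syr-4-(S)-(triethylsilyloxy)butanal | O=CC[C@H](CO)[C@H](O[Si](CC)(CC)CC)c1cc(OC)c(O[Si](C(C)C)(C(C)C)C(C)C)c(OC)c1 | intermediate
23 | (4R)-4-[(S)-Syr(triethylsilyloxy)methyl]tetrahydrofuran-2-ol (anomer mixture) | OC1C[C@H](CO1)[C@H](O[Si](CC)(CC)CC)c1cc(OC)c(O[Si](C(C)C)(C(C)C)C(C)C)c(OC)c1 | intermediate
24 | (4R)-4-[(S)-Syr(triethylsilyloxy)methyl]dihydrofuran-2(3H)-one | O=C1C[C@H](CO1)[C@H](O[Si](CC)(CC)CC)c1cc(OC)c(O[Si](C(C)C)(C(C)C)C(C)C)c(OC)c1 | intermediate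
25 | potassium enolate of 24 | [O-]C1=C[C@H](CO1)[C@H](O[Si](CC)(CC)CC)c1cc(OC)c(O[Si](C(C)C)(C(C)C)C(C)C)c(OC)c1.[K+] | intermediate
26 | (3S,4R)-3-[(S)-BF(hydroxy)methyl]-4-[(S)-Syr(triethylsilyloxy)methyl]dihydrofuran-2(3H)-one | O=C1[C@H]([C@H](O)c2cc(OC)c3O[C@H](c4ccc(O[Si](C(C)C)(C(C)C)C(C)C)c(OC)c4)[C@H](CO[Si](c4ccccc4)(c4ccccc4)C(C)(C)C)c3c2)[C@H](CO1)[C@H](O[Si](CC)(CC)CC)c1cc(OC)c(O[Si](C(C)C)(C(C)C)C(C)C)c(OC)c1 | intermediate
27 | (1S,2R,3R,4S)-1-BF-2,3-bis(hydroxymethyl)-4-Syr-4-(triethylsilyloxy)butan-1-ol | OC[C@H]([C@H](O)c2cc(OC)c3O[C@H](c4ccc(O[Si](C(C)C)(C(C)C)C(C)C)c(OC)c4)[C@H](CO[Si](c4ccccc4)(c4ccccc4)C(C)(C)C)c3c2)[C@H](CO)[C@H](O[Si](CC)(CC)CC)c1cc(OC)c(O[Si](C(C)C)(C(C)C)C(C)C)c(OC)c1 | intermediate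
28 | (1S,2R,3R,4S)-1-BF-4-Syr-2,3-bis(hydroxymethyl)butane-1,4-diol | OC[C@H]([C@H](O)c2cc(OC)c3O[C@H](c4ccc(O[Si](C(C)C)(C(C)C)C(C)C)c(OC)c4)[C@H](CO[Si](c4ccccc4)(c4ccccc4)C(C)(C)C)c3c2)[C@H](CO)[C@H](O)c1cc(OC)c(O[Si](C(C)C)(C(C)C)C(C)C)c(OC)c1 | intermediate
29 | bis(methanesulfonate) of the two primary alcohols of 28 | CS(=O)(=O)OC[C@H]([C@H](O)c2cc(OC)c3O[C@H](c4ccc(O[Si](C(C)C)(C(C)C)C(C)C)c(OC)c4)[C@H](CO[Si](c4ccccc4)(c4ccccc4)C(C)(C)C)c3c2)[C@H](COS(C)(=O)=O)[C@H](O)c1cc(OC)c(O[Si](C(C)C)(C(C)C)C(C)C)c(OC)c1 | intermediate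
30 | (1S,3aR,4S,6aR)-1-BF-4-Syr-tetrahydro-1H,3H-furo[3,4-c]furan (tris-silyl ether of the target) | COc1cc([C@H]2Oc3c(OC)cc([C@H]4OC[C@H]5[C@@H]4CO[C@@H]5c4cc(OC)c(O[Si](C(C)C)(C(C)C)C(C)C)c(OC)c4)cc3[C@H]2CO[Si](c2ccccc2)(c2ccccc2)C(C)(C)C)ccc1O[Si](C(C)C)(C(C)C)C(C)C | intermediate
31 | CNP0126146.1 | COc1cc([C@H]2Oc3c(OC)cc([C@H]4OC[C@H]5[C@@H]4CO[C@@H]5c4cc(OC)c(O)c(OC)c4)cc3[C@H]2CO)ccc1O | target

Total step count: 17.
Longest linear sequence: 10 steps (steps 1–6, then 14–17). The lactone branch (step 7 or 8, then 9–13, then 14–17) is equally long.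

Steps most likely to fail

Step 5. Three processes could erode the cyclisation:
- proton transfer from the benzylic C2–H to the aryllithium, followed by β-elimination that tears the oxirane open;
- attack at the terminal oxirane carbon;
- leakage of the aldehyde mask.

The fallback forms C2–C3 instead of C3–C3a by a cis-selective rhodium carbenoid C–H insertion. It sets out from 2 and 6 and comes back at 11.
- NaBH4 in MeOH reduces 2 to [3-methoxy-4-(triisopropylsilyloxy)phenyl]methanol F1.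
- Mitsunobu etherification of F1 with 6 gives 3-bromo-5-methoxy-4-{[3-methoxy-4-(triisopropylsilyloxy)benzyl]oxy}benzaldehyde F2.
- HC(OMe)3 and PPTS in MeOH give its dimethyl acetal F3.
- Negishi-type coupling with the Reformatsky reagent BrZnCH2CO2Me, under Pd(dba)2 and a bulky ferrocenyl di-tert-butylphosphine, gives the methyl arylacetate F4.
- Diazo transfer with 4-acetamidobenzenesulfonyl azide and DBU gives the methyl aryldiazoacetate F5.
- Dirhodium tetrakis(N-phthaloyl-tert-leucinate), Rh2(S-PTTL)4 or its mirror image, whichever leads to the 2S series, in toluene at low temperature inserts the carbenoid into the benzylic O–CH2 bond. This gives the cis methyl (2S,3R)-2,3-dihydrobenzofuran-3-carboxylate F6.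
- LiAlH4 at −20 °C reduces the ester before it can epimerise, giving the cis alcohol acetal F7.
- PPTS in wet acetone then frees the aldehyde, giving 11.

Step 4. Two processes could hurt this step. Partial ionisation of the oxyphosphonium salt would cost configurational purity at the benzylic carbon. Sluggish attack by the doubly ortho-substituted phenoxide would let side reactions of the activated alcohol take over.

The fallback makes the aryl–oxygen bond at the arene by SNAr, with retention at the carbinol carbon. It sets out from 5 and comes back at 7.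
- Mitsunobu inversion of 5 with the small, strongly acidic 4-nitrobenzoic acid is the usual way to invert such epoxy alcohols. It gives (R)-[3-methoxy-4-(triisopropylsilyloxy)phenyl][(R)-oxiran-2-yl]methyl 4-nitrobenzoate F8.
- Brief K2CO3 in MeOH at 0 °C gives the threo alcohol (R)-[3-methoxy-4-(triisopropylsilyloxy)phenyl][(R)-oxiran-2-yl]methanol F9.
- The sodium alkoxide of F9 (NaH, THF, 0 °C) displaces fluoride from purchased 3-bromo-4-fluoro-5-methoxybenzaldehyde, giving 7.

Step 14. Poor simple diastereoselection at the C7 carbinol, or equilibration through retro-aldol, would feed the wrong epimer into the stereoretentive ring closure.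

The fallback sets C7 by reduction instead of by the aldol. It sets out from 24 and 12 and comes back at 26.
- An aldol with LiN(iPr)2 in THF at −78 °C, run without regard to the carbinol centre, gives the C7-epimeric aldol mixture F10.
- Dess–Martin periodinane gives the β-keto lactone F11, whose C8 stays trans because that is the more stable arrangement.
- Zn(BH4)2 in Et2O at low temperature reduces the zinc-chelated 1,3-dicarbonyl unit from the face away from C8', the known route to syn β-hydroxy carbonyl compounds, giving 26.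

Further compounds
F1 | step 5 | [3-methoxy-4-(triisopropylsilyloxy)phenyl]methanol | COc1cc(CO)ccc1O[Si](C(C)C)(C(C)C)C(C)C
F2 | step 5 | 3-bromo-5-methoxy-4-{[3-methoxy-4-(triisopropylsilyloxy)benzyl]oxy}benzaldehyde | COc1cc(COc2c(OC)cc(C=O)cc2Br)ccc1O[Si](C(C)C)(C(C)C)C(C)C
F3 | step 5 | dimethyl acetal of F2 | COc1cc(COc2c(OC)cc(C(OC)OC)cc2Br)ccc1O[Si](C(C)C)(C(C)C)C(C)C
F4 | step 5 | methyl 2-[5-(dimethoxymethyl)-3-methoxy-2-{[3-methoxy-4-(triisopropylsilyloxy)benzyl]oxy}phenyl]acetate | COC(=O)Cc1cc(C(OC)OC)cc(OC)c1OCc1ccc(O[Si](C(C)C)(C(C)C)C(C)C)c(OC)c1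
F5 | step 5 | methyl 2-diazo-2-[5-(dimethoxymethyl)-3-methoxy-2-{[3-methoxy-4-(triisopropylsilyloxy)benzyl]oxy}phenyl]acetate | COC(=O)C(=[N+]=[N-])c1cc(C(OC)OC)cc(OC)c1OCc1ccc(O[Si](C(C)C)(C(C)C)C(C)C)c(OC)c1
F6 | step 5 | methyl (2S,3R)-5-(dimethoxymethyl)-7-methoxy-2-[3-methoxy-4-(triisopropylsilyloxy)phenyl]-2,3-dihydrobenzofuran-3-carboxylate (cis) | COc1cc([C@H]2Oc3c(OC)cc(C(OC)OC)cc3[C@H]2C(=O)OC)ccc1O[Si](C(C)C)(C(C)C)C(C)C
F7 | step 5 | {(2S,3S)-5-(dimethoxymethyl)-7-methoxy-2-[3-methoxy-4-(triisopropylsilyloxy)phenyl]-2,3-dihydrobenzofuran-3-yl}methanol | COc1cc([C@H]2Oc3c(OC)cc(C(OC)OC)cc3[C@H]2CO)ccc1O[Si](C(C)C)(C(C)C)C(C)C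
F8 | step 4 | (R)-[3-methoxy-4-(triisopropylsilyloxy)phenyl][(R)-oxiran-2-yl]methyl 4-nitrobenzoate | COc1cc([C@@H](OC(=O)c2ccc(cc2)[N+](=O)[O-])[C@H]2CO2)ccc1O[Si](C(C)C)(C(C)C)C(C)C
F9 | step 4 | (R)-[3-methoxy-4-(triisopropylsilyloxy)phenyl][(R)-oxiran-2-yl]methanol (threo) | COc1cc([C@@H](O)[C@H]2CO2)ccc1O[Si](C(C)C)(C(C)C)C(C)C
F10 | step 14 | (3S,4R)-3-[BF(hydroxy)methyl]-4-[(S)-Syr(triethylsilyloxy)methyl]dihydrofuran-2(3H)-one, both C7 epimers | O=C1[C@H](C(O)c2cc(OC)c3O[C@H](c4ccc(O[Si](C(C)C)(C(C)C)C(C)C)c(OC)c4)[C@H](CO[Si](c4ccccc4)(c4ccccc4)C(C)(C)C)c3c2)[C@H](CO1)[C@H](O[Si](CC)(CC)CC)c1cc(OC)c(O[Si](C(C)C)(C(C)C)C(C)C)c(OC)c1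
F11 | step 14 | (3S,4R)-3-(BF-carbonyl)-4-[(S)-Syr(triethylsilyloxy)methyl]dihydrofuran-2(3H)-one | O=C1[C@H](C(=O)c2cc(OC)c3O[C@H](c4ccc(O[Si](C(C)C)(C(C)C)C(C)C)c(OC)c4)[C@H](CO[Si](c4ccccc4)(c4ccccc4)C(C)(C)C)c3c2)[C@H](CO1)[C@H](O[Si](CC)(CC)CC)c1cc(OC)c(O[Si](C(C)C)(C(C)C)C(C)C)c(OC)c1
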